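## Structural features

The target is an achiral, depside-type ester of two benzene rings, ring A (the phenol part) and ring B (the benzoyl part), joined only through the O–C(=O) link. Ring A carries, in sequence around the ring, pentyl, hydrogen, hydroxyl, the acyloxy oxygen, hydroxyl and acetyl. Three oxygens are therefore contiguous, the acylated one lies between two free phenols, and acetyl and pentyl sit on adjacent carbons. Ring B is a 4-hydroxy-2-methoxy-6-propylbenzoyl unit: its carboxyl carbon is flanked by methoxy and propyl, and its two oxygens differ (methyl ether ortho, free phenol para). The target has no stereocentre; the only ones in the plan are the adjacent sp3 carbons C4 and C5 of a cyclohexanedione precursor of ring A, and both are erased on aromatisation. The fragile element is the central aryl ester, which can migrate to a neighbouring phenol or be cleaved once a phenoxide or other nucleophile is present; the aryl ketone (reduction) and the electron-rich benzoic acid (decarboxylation in hot acid) also restrict late reagents. The real difficulty is the central C–O bond, since acylating the middle oxygen of a 1,2,3-trioxygenated arene with a di-ortho-substituted acid is disfavoured both by selectivity and by sterics. The key step exploits the pattern of ring A: the two hydroxyl-bearing carbons and the ester-bearing carbon between them are C1, C3 and C2 of a cyclohexane-1,3-dione, and the acetyl/pentyl pair is its C4–C5 bond, so ring A is a dehydrogenated 4-acetyl-5-pentylcyclohexane-1,3-dione whose C2 methylene is the natural site for the third oxygen.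

## Logic of the disconnections

**12 to 11.** The O–CH2Ph bond on the para oxygen of ring B is cut. A benzyl ether is chosen because it can be removed by neutral hydrogenolysis, the one kind of final step that the migration-prone ester tolerates. The gain is that ring B's phenol is silent in all earlier steps. The demand is that hydrogenolysis stops before the aryl ketone is touched.

**11 to 10.** No skeletal bond is cut; ring A is taken back by two hydrogens to a cyclohexane-1,3-dione. In 10 the two future phenols are carbonyl groups and only the middle oxygen is an ester, so three phenolic oxygens never have to be told apart. The demand is a dehydrogenation that spares the ester, the benzyl ether and the product arene.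

**10 to 9 and 4.** The bond cut is the one between ring A carbon C2 and the carboxylate oxygen, not the acyl C–O bond. The shielded acyl carbon of 4 then never has to be attacked: its carboxyl oxygen acts as the nucleophile towards a carbenoid at C2. This is the convergent step and splits the molecule into halves of similar size. The demand is that the acid intercepts the carbenoid faster than the carbonyl and enol oxygens of 9 itself.

**9 to 8.** The C2=N2 bond is cut, leaving the doubly activated methylene of 8. The gain is that the oxygenation site is addressed by acidity alone. The demand is site selectivity for C2 over the second acidic position, the C4 methine next to the acetyl group.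

**8 to 5 and 6.** Two ring bonds of 8 are cut: C4–C5 (acetyl-bearing to pentyl-bearing carbon) and C1–C2 (carbonyl to methylene). This is the largest simplification of the plan, reducing a pentasubstituted ring to two commodity liquids. The demand is that ring closure of the open-chain adduct 7 outruns cleavage of one of its acetyl groups.

**4 to 3.** The acid is masked as its methyl ester (acyl–OCH3 bond). The ester keeps the carboxyl group inert during the two alkylations. The demand is hydrolysis of a di-ortho-substituted ester without decarboxylation.

**3 to 2.** The ortho O–CH3 bond is cut. It is made after the para oxygen is blocked, so no selectivity is needed at that stage. The demand is only a sufficiently forcing alkylation of a chelated phenol.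

**2 to 1.** The para O–CH2Ph bond is cut. The hydrogen bond between the ortho hydroxyl and the ester carbonyl in 1 differentiates the two phenols for free. The demand is that one equivalent of halide and a weak base stop at mono-alkylation.

## Other disconnections considered

**Alternative 1:** The cut is in ring B, at the C1–carboxyl and C6–propyl bonds, both traced to an aryne from the aryl fluoride A1, (3-fluoro-5-methoxyphenoxy)tri(propan-2-yl)silane.
- Forward step: A1 would be lithiated between fluorine and methoxy and lose fluoride to an aryne. A propyl Grignard reagent would add at the aryne carbon remote from methoxy, and carboxylation of the arylmagnesium next to methoxy would give 2-methoxy-6-propyl-4-(triisopropylsilyloxy)benzoic acid A2 in one flask.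
- In favour: two C–C bonds are formed in one operation. The acid arrives free, so the slow saponification of step 3 is avoided; on this point the alternative is better than the chosen plan. A2 could enter step 6 in place of 4, and the ring B sequence would shrink from three steps to two, which is also better.
- Against: three organometallic events must succeed in sequence at low temperature, and the alkyllithium base can itself add to the aryne. The regiochemistry rests on the inductive bias of one methoxy group, whereas the annulation of the chosen plan has no regiochemical alternative. The silyl ether would have to be removed at the end with fluoride, a basic nucleophile, next to an ester that can migrate; hydrogenolysis is the gentler finish.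
- Comparison: the alternative solves only ring B and leaves ring A and the central C–O bond, where the difficulty lies, untouched. It competes with steps 1 to 3 and would be grafted onto steps 4 to 8, not replace them.

**Alternative 2:** The cut is a [4+2] disconnection of ring B at C1–C2 and C5–C6 (benzoate numbering) into diene A3, 1,1-dimethoxy-3-(trimethylsilyloxy)buta-1,3-diene, and alkynoate A4, methyl hex-2-ynoate.
- Forward step: heating A3 with A4 would give a cycloadduct that aromatises by loss of one methoxy group as the alcohol and of the silyl group, giving methyl 4-hydroxy-2-methoxy-6-propylbenzoate A5.
- In favour: the two oxygens of ring B emerge differentiated by construction (the ketene acetal carbon becomes the ortho methyl ether, the silyl enol ether carbon the para phenol). This is better than the chosen plan, where the differentiation depends on the selectivity of step 1 and costs two alkylations. The regiochemistry follows from the polarity of both partners.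
- Against: A3 is hydrolytically labile and takes two steps to make. A4, with a β-alkyl group, is a sluggish dienophile, and prolonged heating costs diene. A5 would still need benzylation to 3 and the same hindered saponification.
- Comparison: counting the cycloaddition, one alkylation, the hydrolysis and the diene preparation, the alternative is at best equal to steps 1 to 3 in step economy. It also leaves ring A and the central ester unsolved.

**Alternative 3:** The cut is the ring B bond between the carboxyl-bearing and the propyl-bearing carbons, opening the arene to the linear chain A6, methyl 3,5,7-trioxodecanoate.
- Forward step: in dilute aqueous base, C2 of A6 would add to the C7 ketone; dehydration and enolisation would give methyl 2,4-dihydroxy-6-propylbenzoate A7.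
- In favour: the step mirrors the biosynthetic folding and aromatises by dehydration alone, with no oxidant. On this mechanistic point it is cleaner than the ring A construction of the chosen plan, which spends an oxidant in step 7. A7 is the same substance as 1, so the alternative does not conflict with the chosen plan; it would supply its starting material, and in outcome the two are equal.
- Against: A6 has to be assembled by polyanion acylation under cryogenic strong-base conditions. It can also close by Claisen-type acylation or by lactonisation to a pyranone, with the outcome depending on pH. The two phenols of A7 are undifferentiated, so steps 1 to 3 would follow unchanged.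
- Comparison: against purchase of 1 the alternative adds at least two steps. Like the other two, it addresses ring B only.

Key step: step 4

Remark on sourcing: 1 and 6 are taken as catalogue compounds (1 is the usual building block of the propyl cannabinoid series, 6 a flavour ingredient); nothing else is assumed.

Step 1
Reactants: 1 methyl 2,4-dihydroxy-6-propylbenzoate
Product: 2 methyl 4-(benzyloxy)-2-hydroxy-6-propylbenzoate
Conditions: BnBr (1.05 equiv), K2CO3 (1.2 equiv), acetone, reflux
Reagents that add atoms: benzyl bromide, BrCc1ccccc1
Why: Williamson ether synthesis; the 2-hydroxyl is tied up in a hydrogen bond to the ester carbonyl and is less acidic and less nucleophilic than the 4-hydroxyl para to the ester, so one equivalent of halide with a weak base should alkylate the 4-oxygen only.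

Step 2
Reactants: 2 methyl 4-(benzyloxy)-2-hydroxy-6-propylbenzoate
Product: 3 methyl 4-(benzyloxy)-2-methoxy-6-propylbenzoate
Conditions: MeI (2 equiv), K2CO3 (2.5 equiv), DMF, 40 °C
Reagents that add atoms: iodomethane, CI
Why: Williamson methylation of the remaining chelated phenol, which needs the more polar solvent and excess reagent; no other nucleophilic site is left in the molecule.

Step 3
Reactants: 3 methyl 4-(benzyloxy)-2-methoxy-6-propylbenzoate
Product: 4 4-(benzyloxy)-2-methoxy-6-propylbenzoic acid
Conditions: KOH (6 equiv), DMSO/H2O 4:1, 90 °C; then 1 M HCl, 0 °C, to pH 3
Reagents that add atoms: potassium hydroxide, [K+].[OH-] (the hydroxide oxygen ends up in the carboxyl group)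
Why: Saponification of a di-ortho-substituted benzoate, slow in alcohols but workable with poorly solvated hydroxide in aqueous DMSO; benzyl and methyl aryl ethers are inert to hydroxide, and cold acidification should avoid protodecarboxylation of the electron-rich acid.

Step 4
Reactants: 5 pentane-2,4-dione; 6 ethyl (E)-oct-2-enoate
Product: 8 (4RS,5RS)-4-acetyl-5-pentylcyclohexane-1,3-dione (trans; racemic; largely enolised), via ethyl 3-(2,4-dioxopentan-3-yl)octanoate 7 (not isolated)
Conditions: 5 (1.1 equiv), t-BuOK (1.1 equiv), THF/t-BuOH 5:1, 0 °C; 6 (1.0 equiv), 60 °C; then t-BuOK (1.2 equiv), 65 °C; 2 M HCl to pH 2
Reagents that add atoms: none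
Why: The potassium enolate of 5 adds in Michael fashion to the β-carbon of 6, which forms the C4–C5 bond of the future ring, and proton transfer parks the adduct as the stabilised diketonate of 7. The second portion of tert-butoxide gives an equilibrium amount of the terminal enolate (the β-diketone dianion) at one of the two equivalent acetyl methyl groups, and this carbon attacks the ester carbonyl and expels ethoxide in a Claisen condensation of the Dieckmann type, which forms the C1–C2 bond. The ring closure is 6-(enolendo)-exo-trig, a favoured mode, and no other ring size is within reach because the other enolate carbons could only close four-membered rings. The closest known reaction type is the tandem Michael–Claisen synthesis of 5-alkylcyclohexane-1,3-diones from β-dicarbonyl donors and α,β-unsaturated esters. The two new stereocentres C4 and C5 are not set by any reagent: C4 is a β-diketone methine and epimerises freely, so the diequatorial trans isomer should prevail under thermodynamic control, and both centres disappear in step 7. The selectivity that matters is chemoselectivity, ring closure in preference to retro-Claisen loss of an acetyl group from 7; a hindered and poorly nucleophilic alkoxide in THF, the storage of 7 as its enolate before excess base is present, and the final deprotonation of the acidic product to its dianion should secure it. O-Acylation of the diketonate to an enol lactone is reversible under these conditions and should drain into the same product.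

Step 5
Reactants: 8 (4RS,5RS)-4-acetyl-5-pentylcyclohexane-1,3-dione
Product: 9 (4RS,5RS)-4-acetyl-2-diazo-5-pentylcyclohexane-1,3-dione (trans; racemic)
Conditions: p-ABSA (1.0 equiv), Et3N (1.1 equiv), MeCN, 0 °C to rt
Reagents that add atoms: 4-acetamidobenzenesulfonyl azide (p-ABSA), CC(=O)Nc1ccc(cc1)S(=O)(=O)N=[N+]=[N-]
Why: Regitz diazo transfer to the C2 methylene of a cyclic 1,3-dione; with one equivalent of a weak base only the much more acidic ring dione is deprotonated, so the C4 methine next to the acetyl group should stay untouched, and the shelf-stable sulfonyl azide and a stabilised acceptor/acceptor diazo product keep the hazard low.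

Step 6
Reactants: 9 (4RS,5RS)-4-acetyl-2-diazo-5-pentylcyclohexane-1,3-dione; 4 4-(benzyloxy)-2-methoxy-6-propylbenzoic acid
Product: 10 3-acetyl-2,6-dioxo-4-pentylcyclohexyl 4-(benzyloxy)-2-methoxy-6-propylbenzoate (racemic; acetyl and pentyl trans; the acyloxy-bearing carbon is not a fixed stereocentre because the compound is enolised)
Conditions: Rh2(OAc)4 (2 mol %), PhCF3, 60 °C, slow addition of 9 (1.3 equiv) to 4
Reagents that add atoms: none
Why: Carbenoid O–H insertion: Rh2(OAc)4 turns the diazo dione into an electrophilic carbenoid, the carboxyl oxygen of 4 adds to it and a proton shift gives the 2-acyloxy dione, a known reaction of carboxylic acids with 2-diazo-1,3-dicarbonyl compounds. The new bond is to the ring A carbon and not to the shielded acyl carbon, so the two ortho substituents of 4 are no obstacle, and the same shielding should slow any later acyl migration to the neighbouring enol oxygens.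

Step 7
Reactants: 10 3-acetyl-2,6-dioxo-4-pentylcyclohexyl 4-(benzyloxy)-2-methoxy-6-propylbenzoate
Product: 11 3-acetyl-2,6-dihydroxy-4-pentylphenyl 4-(benzyloxy)-2-methoxy-6-propylbenzoate
Conditions: DDQ (1.1 equiv), toluene, 80 °C
Reagents that add atoms: none
Why: DDQ dehydrogenation of a cyclohexane-1,3-dione to a resorcinol: hydride abstraction from the dienol at the pentyl-bearing or the methylene carbon, proton loss and tautomerisation give the arene. Both sp3 stereocentres vanish, and the three oxygens arrive already differentiated, two as free phenols and the middle one as the ester; neither ring carries an activated benzylic position that DDQ should attack.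

Step 8
Reactants: 11 3-acetyl-2,6-dihydroxy-4-pentylphenyl 4-(benzyloxy)-2-methoxy-6-propylbenzoate
Product: 12 3-acetyl-2,6-dihydroxy-4-pentylphenyl 4-hydroxy-2-methoxy-6-propylbenzoate (target)
Conditions: H2 (1 atm), 10% Pd/C, EtOAc, rt
Reagents that add atoms: none
Why: Hydrogenolysis of an aryl benzyl ether under neutral conditions, so no phenoxide is formed and the central ester should neither migrate nor cleave; at 1 atm and room temperature the hydrogen-bonded aryl ketone and the aryl ester are expected to survive if the reaction is stopped after one equivalent of hydrogen.

## Compound list

1 | methyl 2,4-dihydroxy-6-propylbenzoate | CCCc1cc(O)cc(O)c1C(=O)OC | starting material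
2 | methyl 4-(benzyloxy)-2-hydroxy-6-propylbenzoate | CCCc1cc(OCc2ccccc2)cc(O)c1C(=O)OC | intermediate
3 | methyl 4-(benzyloxy)-2-methoxy-6-propylbenzoate | CCCc1cc(OCc2ccccc2)cc(OC)c1C(=O)OC | intermediate
4 | 4-(benzyloxy)-2-methoxy-6-propylbenzoic acid | CCCc1cc(OCc2ccccc2)cc(OC)c1C(O)=O | intermediate
5 | pentane-2,4-dione | CC(=O)CC(C)=O | starting material
6 | ethyl (E)-oct-2-enoate | CCCCC/C=C/C(=O)OCC | starting material
7 | ethyl (3RS)-3-(2,4-dioxopentan-3-yl)octanoate (racemic, one enantiomer drawn; present as its potassium enolate) | CCCCC[C@@H](CC(=O)OCC)C(C(C)=O)C(C)=O | intermediate (not isolated)
8 | (4RS,5RS)-4-acetyl-5-pentylcyclohexane-1,3-dione (trans, racemic, one enantiomer drawn; largely enolised) | CCCCC[C@H]1CC(=O)CC(=O)[C@@H]1C(C)=O | intermediate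
9 | (4RS,5RS)-4-acetyl-2-diazo-5-pentylcyclohexane-1,3-dione (trans, racemic, one enantiomer drawn) | CCCCC[C@H]1CC(=O)C(=[N+]=[N-])C(=O)[C@@H]1C(C)=O | intermediate
10 | 3-acetyl-2,6-dioxo-4-pentylcyclohexyl 4-(benzyloxy)-2-methoxy-6-propylbenzoate (racemic, acetyl and pentyl trans, one enantiomer drawn; acyloxy-bearing carbon undefined, enolised) | CCCCC[C@H]1CC(=O)C(OC(=O)c2c(CCC)cc(OCc3ccccc3)cc2OC)C(=O)[C@@H]1C(C)=O | intermediate
11 | 3-acetyl-2,6-dihydroxy-4-pentylphenyl 4-(benzyloxy)-2-methoxy-6-propylbenzoate | CCCCCc1cc(O)c(OC(=O)c2c(CCC)cc(OCc3ccccc3)cc2OC)c(O)c1C(C)=O | intermediate
12 | 3-acetyl-2,6-dihydroxy-4-pentylphenyl 4-hydroxy-2-methoxy-6-propylbenzoate | CCCCCc1cc(O)c(OC(=O)c2c(CCC)cc(O)cc2OC)c(O)c1C(C)=O | target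

## Step count and least certain steps

Total: 8 steps. Longest linear sequence: 6 steps (steps 1, 2, 3, 6, 7, 8); the ring A branch contributes 5 (steps 4 to 8).

**Step 4 (key step).** The likeliest failure is cleavage of an acetyl group from the Michael adduct by alkoxide before the ring closes. A sluggish conjugate addition to the β-alkylated acceptor, with reversible O-acylation holding material back as an enol lactone, is the second risk. The fallback separates the two events. It sets out from 5 and 6: the conjugate addition is run with a substoichiometric carbonate base (Cs2CO3, DMSO, 50 °C) and 7 is isolated. Then 7 is converted with lithium diisopropylamide (2.3 equiv, THF, −78 to 0 °C) into its β-diketone dianion, which carries its reactive charge on the terminal carbon and should acylate there on the ester with no free alkoxide present. Acidification brings the sequence back to the route at 8. No compound outside the list is made (F0).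

**Step 6.** The carbenoid may be diverted by the substrate's own oxygens. The C4 acetyl group stands in a 1,3-relation to the carbenoid carbon across C3, so carbonyl ylide formation or insertion into an enol O–H of a second molecule can compete; Wolff ring contraction is possible at the temperature needed. The fallback avoids carbenoids altogether and sets out from 4 and 8. Ligand exchange of PhI(OAc)2 with 4 (2 equiv, acetic acid removed under vacuum) gives the trivalent iodine dicarboxylate phenyl-λ3-iodanediyl bis[4-(benzyloxy)-2-methoxy-6-propylbenzoate] F1. With 8 in MeCN, F1 should transfer one acyloxy group to C2 by attack of the dione enol on iodine and reductive ligand coupling, the known α-acyloxylation of 1,3-dicarbonyl compounds with [bis(acyloxy)iodo]arenes. The sequence returns at 10, one equivalent of 4 is recovered, and step 5 is no longer needed.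

**Step 5.** Diazo transfer may also take place at the second acidic site, the C4 methine between the C3 carbonyl and the acetyl group, which would end in loss of the acetyl group; a second transfer after the first is a further risk. The fallback sets out from 8. PhI(OAc)2 and Na2CO3 in MeOH should give the iodonium ylide 4-acetyl-5-pentyl-2-(phenyl-λ3-iodanylidene)cyclohexane-1,3-dione F2; only a methylene between two carbonyls can form such an ylide, so C2 is addressed by construction. F2 is an established carbene precursor and, with Rh2(OAc)4 or Cu(acac)2 and 4, should undergo the same O–H insertion. The sequence returns at 10.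

**Step 7.** Hydride abstraction may be incomplete or unselective, with adduct formation between DDQ and the enol, over-oxidation of the electron-rich product, or attack at the benzyl ether. The fallback sets out from 10 and puts a leaving group on the doubly activated carbon instead. PhSeCl and pyridine in CH2Cl2 should selenenylate the acetyl-bearing carbon, anti to the pentyl group, to give 3-acetyl-2,6-dioxo-4-pentyl-3-(phenylselanyl)cyclohexyl 4-(benzyloxy)-2-methoxy-6-propylbenzoate F3. Oxidation with H2O2 and syn-elimination of the selenoxide towards the hydrogen on the pentyl-bearing carbon would give the cyclohexenedione, which tautomerises to the arene. The sequence returns at 11.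

**Step 3.** Hydrolysis of the doubly shielded ester may be slow, and the product may lose carbon dioxide during acidification. The fallback sets out from 3 and reaches the acid by oxidation instead of hydrolysis. LiAlH4 in THF, a small hydride that reaches the hindered carbonyl, should give [4-(benzyloxy)-2-methoxy-6-propylphenyl]methanol F4. MnO2 in CH2Cl2 would oxidise it to 4-(benzyloxy)-2-methoxy-6-propylbenzaldehyde F5, and Pinnick oxidation (NaClO2, NaH2PO4, 2-methylbut-2-ene, t-BuOH/H2O) would give the acid under nearly neutral conditions. The sequence returns at 4.

## Further compounds

F0 | step 4 | none | none
F1 | step 6 | phenyl-λ3-iodanediyl bis[4-(benzyloxy)-2-methoxy-6-propylbenzoate] | CCCc1cc(OCc2ccccc2)cc(OC)c1C(=O)OI(c1ccccc1)OC(=O)c1c(CCC)cc(OCc2ccccc2)cc1OC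
F2 | step 5 | 4-acetyl-5-pentyl-2-(phenyl-λ3-iodanylidene)cyclohexane-1,3-dione (trans, racemic, one enantiomer drawn) | CCCCC[C@H]1CC(=O)[C-]([I+]c2ccccc2)C(=O)[C@@H]1C(C)=O
F3 | step 7 | 3-acetyl-2,6-dioxo-4-pentyl-3-(phenylselanyl)cyclohexyl 4-(benzyloxy)-2-methoxy-6-propylbenzoate (racemic, selenium anti to pentyl, one enantiomer drawn; acyloxy-bearing carbon undefined) | CCCCC[C@H]1CC(=O)C(OC(=O)c2c(CCC)cc(OCc3ccccc3)cc2OC)C(=O)[C@@]1([Se]c1ccccc1)C(C)=O
F4 | step 3 | [4-(benzyloxy)-2-methoxy-6-propylphenyl]methanol | CCCc1cc(OCc2ccccc2)cc(OC)c1CO
F5 | step 3 | 4-(benzyloxy)-2-methoxy-6-propylbenzaldehyde | CCCc1cc(OCc2ccccc2)cc(OC)c1C=O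
A1 | alternative 1 | (3-fluoro-5-methoxyphenoxy)tri(propan-2-yl)silane | COc1cc(F)cc(O[Si](C(C)C)(C(C)C)C(C)C)c1
A2 | alternative 1 | 2-methoxy-6-propyl-4-(triisopropylsilyloxy)benzoic acid | CCCc1cc(O[Si](C(C)C)(C(C)C)C(C)C)cc(OC)c1C(O)=O
A3 | alternative 2 | 1,1-dimethoxy-3-(trimethylsilyloxy)buta-1,3-diene | COC(OC)=CC(=C)O[Si](C)(C)C
A4 | alternative 2 | methyl hex-2-ynoate | CCCC#CC(=O)OC
A5 | alternative 2 | methyl 4-hydroxy-2-methoxy-6-propylbenzoate | CCCc1cc(O)cc(OC)c1C(=O)OC
A6 | alternative 3 | methyl 3,5,7-trioxodecanoate | CCCC(=O)CC(=O)CC(=O)CC(=O)OC
A7 | alternative 3 | methyl 2,4-dihydroxy-6-propylbenzoate (identical with 1) | CCCc1cc(O)cc(O)c1C(=O)OC
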